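**Assumptions (one line each)**
- 3,5-Bis(benzyloxy)phenol, 3,4,5-tris(benzyloxy)benzaldehyde, (triphenylphosphoranylidene)acetaldehyde and 5-hydroxyvanillin are taken as commercial.
- The (R,R)-TsDPEN-Ru catalyst is assumed to give the (2R,3R) enantiomer; if it gives the enantiomer, the (S,S)-catalyst is used.

## Retrosynthetic overview
1. Target ← global debenzylation of a hepta-O-benzyl ester ← Steglich coupling of penta-O-benzyl-(–)-EGC with 4,5-bis(benzyloxy)-3-methoxybenzoic acid.
2. Penta-O-benzyl-EGC (2,3-cis) ← Ru-catalysed asymmetric transfer hydrogenation with dynamic kinetic resolution (ATH–DKR) of a racemic, rapidly epimerising 2-aryl-chroman-3-one. This one step sets C2 and C3 together, so no asymmetric dihydroxylation and no benzylic SN2 are needed.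
3. Chroman-3-one ← Meinwald rearrangement of the epoxide of a 2-aryl-2H-chromene (flav-3-ene).
4. The pyran ring is formed in a single step from 3,5-bis(benzyloxy)phenol and a cinnamaldehyde, by boronate-directed ortho-hydroxyalkylation and 6π-oxa-electrocyclisation. The A and B rings are built in before the pyran ring.

## Route

**Step 1**
Reactants: 1 (3,4,5-tris(benzyloxy)benzaldehyde); 2 ((triphenylphosphoranylidene)acetaldehyde)
Product: 3 ((E)-3-[3,4,5-tris(benzyloxy)phenyl]propenal)
Conditions: PhMe, 90 °C, 16 h
Reagents that add atoms: 2, O=CC=P(c1ccccc1)(c1ccccc1)c1ccccc1 (supplies the =CH–CHO unit)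
Why: Wittig olefination with a stabilised ylide gives the E-enal. No stereocentre is formed.

**Step 2**
Reactants: 3; 4 (3,5-bis(benzyloxy)phenol)
Product: 5 ((±)-5,7-bis(benzyloxy)-2-[3,4,5-tris(benzyloxy)phenyl]-2H-chromene)
Conditions: PhB(OH)2 (1.2 equiv), EtCO2H (0.2 equiv), PhMe, Dean–Stark, 110 °C; phenol 4 in excess
Reagents that add atoms: none (the boron reagent is lost and water is released)
Why: This is the phenylboronic-acid-mediated 2H-chromene synthesis. The aryl boronate delivers the enal carbonyl carbon to the ortho carbon, and the resulting o-quinone methide closes by 6π-oxa-electrocyclisation. C2 and C6 of phenol 4 are equivalent, so there is no regiochemistry problem. The C2 stereocentre is deliberately racemic, because step 4 will erase it.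

**Step 3**
Reactants: 5; 6 (dimethyldioxirane)
Product: 7 ((±)-5,7-bis(benzyloxy)-2-[3,4,5-tris(benzyloxy)phenyl]chroman-3-one)
Conditions: DMDO (1.1 equiv, ~0.07 M in acetone), CH2Cl2, 0 °C, 30 min; then BF3·OEt2 (10 mol%), –40 °C, 15 min. Use the crude ketone immediately.
Reagents that add atoms: 6, CC1(C)OO1 (the O atom ends up as the C3 carbonyl)
Why: DMDO epoxidises the electron-rich C3=C4 alkene under neutral conditions. Catalytic Lewis acid then ionises the C4–O bond, giving a cation stabilised by the trioxygenated A ring, and a 1,2-hydride shift from C3 gives the ketone (Meinwald rearrangement). C2 stays racemic and epimerisable.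

**Step 4**
Reactants: 7
Product: 8 ((2R,3R)-5,7,3',4',5'-penta-O-benzyl-epigallocatechin)
Conditions: (R,R)-RuCl(p-cymene)(TsDPEN) (3 mol%), HCO2H/Et3N (5:2), CH2Cl2, 30 °C, 24 h
Reagents that add atoms: none (only hydrogen is delivered)
Why: Ru–H reduction of the C3 ketone under dynamic kinetic resolution gives the cis alcohol and sets both stereocentres.
Proposed new method: the C2–H of 7 is flanked by C=O, aryl and ring O, so Et3N epimerises the ketone far faster than it is reduced. The chiral Ru–H then reduces one ketone enantiomer through the CH/π-stabilised six-membered transition state, giving the 2-aryl/3-OH cis alcohol, and the whole racemate funnels into one (2R,3R) product. The closest known reaction is Ru–TsDPEN ATH–DKR of isoflavanones (3-aryl-chroman-4-ones) to cis-isoflavanols and of 2-aryl-1-tetralones.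

**Step 5**
Reactants: 9 (5-hydroxyvanillin); 10 (benzyl bromide)
Product: 11 (4,5-bis(benzyloxy)-3-methoxybenzaldehyde)
Conditions: BnBr (2.5 equiv), K2CO3, DMF, 60 °C, 6 h
Reagents that add atoms: 10, BrCc1ccccc1 (two Bn groups)
Why: Williamson O-benzylation of the two phenols. The aldehyde is untouched and there are no stereocentres.

**Step 6**
Reactants: 11; 12 (sodium chlorite)
Product: 13 (4,5-bis(benzyloxy)-3-methoxybenzoic acid)
Conditions: NaClO2, NaH2PO4, 2-methyl-2-butene, tBuOH/H2O, rt, 3 h
Reagents that add atoms: 12, [Na+].[O-]Cl=O (supplies the carboxylic acid O)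
Why: Pinnick oxidation. 2-Methyl-2-butene scavenges HOCl, which protects the electron-rich arene and the benzyl ethers.

**Step 7**
Reactants: 8; 13
Product: 14 (hepta-O-benzyl-(–)-epigallocatechin 3-(3-O-methylgallate))
Conditions: DCC, DMAP, CH2Cl2, 0 °C to rt, 16 h
Reagents that add atoms: none (13 is a numbered reactant and DCC is only a dehydrating agent)
Why: Steglich esterification of the single free (axial) 3-OH. All other oxygens are benzylated, so there is no regiochemistry issue, and C3 is not attacked so its configuration is retained. C2–H is not acidified, so it does not epimerise.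

**Step 8**
Reactants: 14
Product: 15 (target)
Conditions: H2 (1 atm), Pd(OH)2/C, THF/MeOH (1:1), rt, 12 h
Reagents that add atoms: none (only hydrogen is added)
Why: Hydrogenolysis removes all seven benzyl ethers, and the aryl methyl ether, the ester and both stereocentres survive. This is the standard EGCG endgame.

## Compound list
1 | 3,4,5-tris(benzyloxy)benzaldehyde | O=Cc1cc(OCc2ccccc2)c(OCc2ccccc2)c(OCc2ccccc2)c1 | starting material
2 | (triphenylphosphoranylidene)acetaldehyde | O=CC=P(c1ccccc1)(c1ccccc1)c1ccccc1 | starting material (reagent)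
3 | (E)-3-[3,4,5-tris(benzyloxy)phenyl]propenal | O=C/C=C/c1cc(OCc2ccccc2)c(OCc2ccccc2)c(OCc2ccccc2)c1 | intermediate
4 | 3,5-bis(benzyloxy)phenol | Oc1cc(OCc2ccccc2)cc(OCc2ccccc2)c1 | starting material
5 | (±)-5,7-bis(benzyloxy)-2-[3,4,5-tris(benzyloxy)phenyl]-2H-chromene | C1(c2cc(OCc3ccccc3)c(OCc3ccccc3)c(OCc3ccccc3)c2)C=Cc2c(OCc3ccccc3)cc(OCc3ccccc3)cc2O1 | intermediate (C2 racemic)
6 | dimethyldioxirane | CC1(C)OO1 | starting material (reagent)
7 | (±)-5,7-bis(benzyloxy)-2-[3,4,5-tris(benzyloxy)phenyl]chroman-3-one | O=C1Cc2c(OCc3ccccc3)cc(OCc3ccccc3)cc2OC1c2cc(OCc3ccccc3)c(OCc3ccccc3)c(OCc3ccccc3)c2 | intermediate (C2 racemic)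
8 | (2R,3R)-penta-O-benzyl-epigallocatechin | O[C@@H]2Cc3c(OCc4ccccc4)cc(OCc4ccccc4)cc3O[C@@H]2c2cc(OCc4ccccc4)c(OCc4ccccc4)c(OCc4ccccc4)c2 | intermediate
9 | 5-hydroxyvanillin (4,5-dihydroxy-3-methoxybenzaldehyde) | COc1cc(C=O)cc(O)c1O | starting material
10 | benzyl bromide | BrCc1ccccc1 | starting material (reagent)
11 | 4,5-bis(benzyloxy)-3-methoxybenzaldehyde | COc1cc(C=O)cc(OCc2ccccc2)c1OCc1ccccc1 | intermediate
12 | sodium chlorite | [Na+].[O-]Cl=O | starting material (reagent)
13 | 4,5-bis(benzyloxy)-3-methoxybenzoic acid | COc1cc(C(=O)O)cc(OCc2ccccc2)c1OCc1ccccc1 | intermediate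
14 | hepta-O-benzyl-(–)-epigallocatechin 3-(3-O-methylgallate) | COc1cc(C(=O)O[C@@H]2Cc3c(OCc4ccccc4)cc(OCc4ccccc4)cc3O[C@@H]2c2cc(OCc4ccccc4)c(OCc4ccccc4)c(OCc4ccccc4)c2)cc(OCc2ccccc2)c1OCc1ccccc1 | intermediate
15 | (–)-epigallocatechin 3-(3-O-methylgallate) | COc1cc(C(=O)O[C@@H]2Cc3c(O)cc(O)cc3O[C@@H]2c2cc(O)c(O)c(O)c2)cc(O)c1O | target

## Totals
- Total steps: 8.
- Longest linear sequence: 6 (1 → 3 → 5 → 7 → 8 → 14 → 15, with the benzoic acid branch 9 → 11 → 13 joining at step 7).

## Three steps most likely to fail
1. **Step 4 (ATH–DKR).** The ketone may oxidise or racemise before reduction, the cis/trans ratio may be poor, or the catalyst may give the wrong enantiomer.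
   Fallback: reduce 7 with L-Selectride at –78 °C to give racemic cis-8, then resolve the enantiomers by preparative chiral HPLC.
2. **Step 3 (epoxidation/Meinwald).** The epoxide may be opened by adventitious water to the 3,4-diol, or the rearrangement may not stop at the ketone.
   Fallback: hydroborate 5 (BH3·SMe2, then NaBO3) to the racemic flavan-3-ol and oxidise with Dess–Martin periodinane to give 7 (two steps, no cationic intermediate).
3. **Step 2 (chromene formation).** The electron-rich enal 3 is a poor electrophile, so the yield may be low or the o-quinone methide may dimerise.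
   Fallback: build the flav-3-ene by ring-closing metathesis instead. Ortho-formylate phenol 4 and methylenate to the 2-vinylphenol, Mitsunobu-couple it with racemic 1-[3,4,5-tris(benzyloxy)phenyl]prop-2-en-1-ol, and close with Grubbs II.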